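**Retrosynthetic overview**
- The target is reached by hydrogenolysis of its 4',5,7-tribenzyl ether, which comes from a 5,7-difluoroflavone by twofold SNAr with benzyl oxide.
- Feature the plan rests on: in ring A the aryl ether bond O-1–C-8a and the C-5–O and C-7–O bonds all lie ortho or para to the C-4 carbonyl, so ring A can be bought as a 2,4,6-trifluorobenzoyl unit whose three fluorides are exchanged for oxygen.
- Key disconnections: C-3–C-4 (C-acylation of a ring-B methyl ketone enolate) and O-1–C-8a (intramolecular SNAr).
- Ring order: ring C is the only ring made (step 6); rings A and B are bought as arenes.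
- The ring-B ketone comes from syringaldehyde by benzylation, bromination at C-2, copper-catalysed methoxylation, MeMgBr addition and oxidation.

Key step: step 6

Remark: the target has no stereocentre. The carbinol centre made in step 4 is racemic and is removed in step 5. The 1,3-dione of step 6 is drawn as its diketo tautomer.

**Step 1**
Reactants: 1 syringaldehyde (4-hydroxy-3,5-dimethoxybenzaldehyde)
Product: 2 4-(benzyloxy)-3,5-dimethoxybenzaldehyde
Conditions: BnBr, K2CO3, DMF, 60 °C
Reagents that add atoms: benzyl bromide, BrCc1ccccc1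
Why: Williamson ether synthesis at the only acidic site; the benzyl ether blocks O-4' with a group that later leaves by hydrogenolysis together with the ring-A benzyl ethers.

**Step 2**
Reactants: 2 4-(benzyloxy)-3,5-dimethoxybenzaldehyde
Product: 3 4-(benzyloxy)-2-bromo-3,5-dimethoxybenzaldehyde
Conditions: NBS, DMF, rt, dark
Reagents that add atoms: N-bromosuccinimide, O=C1CCC(=O)N1Br
Why: Electrophilic aromatic bromination; C-2 and C-6 are equivalent and each is ortho to one methoxy group and para to the other (the pattern under which 3,4,5-trimethoxybenzaldehyde takes up a single bromine), the formyl group and the first bromine slow a second substitution, and polar dark conditions avoid radical attack at the benzylic CH2.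

**Step 3**
Reactants: 3 4-(benzyloxy)-2-bromo-3,5-dimethoxybenzaldehyde
Product: 4 4-(benzyloxy)-2,3,5-trimethoxybenzaldehyde
Conditions: NaOMe, CuBr (10 mol%), MeOH/DMF, 100 °C
Reagents that add atoms: sodium methoxide, [Na+].[O-]C
Why: Ullmann-type copper-catalysed methoxylation of an aryl bromide, assisted by the ortho formyl group, should complete the contiguous 2,3,4,5-oxygen pattern of ring B; the aldehyde cannot enolise and the benzyl and methyl ethers are inert to methoxide.

**Step 4**
Reactants: 4 4-(benzyloxy)-2,3,5-trimethoxybenzaldehyde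
Product: 5 rac-1-[4-(benzyloxy)-2,3,5-trimethoxyphenyl]ethanol
Conditions: MeMgBr, THF, 0 °C; aq NH4Cl
Reagents that add atoms: methylmagnesium bromide, C[Mg]Br
Why: Grignard 1,2-addition to the aldehyde should give the secondary benzylic alcohol; the new carbinol centre forms as a racemate, which does not matter because step 5 removes it.

**Step 5**
Reactants: 5 rac-1-[4-(benzyloxy)-2,3,5-trimethoxyphenyl]ethanol
Product: 6 1-[4-(benzyloxy)-2,3,5-trimethoxyphenyl]ethanone
Conditions: Dess–Martin periodinane, CH2Cl2, rt
Reagents that add atoms: none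
Why: Dess–Martin oxidation of a secondary benzylic alcohol to the aryl methyl ketone under near-neutral conditions that should leave the ethers and the electron-rich ring untouched.

**Step 6**
Reactants: 6 1-[4-(benzyloxy)-2,3,5-trimethoxyphenyl]ethanone; 7 2,4,6-trifluorobenzoyl chloride
Product: 10 4'-(benzyloxy)-5,7-difluoro-2',3',5'-trimethoxyflavone, via lithium enolate 8 (not isolated), via 1,3-dione 9 (not isolated)
Conditions: LiN(SiMe3)2 (2.2 equiv), THF, −78 °C; 7, −78 to 0 °C; aq NH4Cl; then crude 9, K2CO3, DMF, 90 °C
Reagents that add atoms: none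
Why: LiN(SiMe3)2 should convert 6 fully into lithium enolate 8, which attacks the acid chloride through carbon (Claisen-type C-acylation, forming C-3–C-4) to give dione 9; with K2CO3 in DMF the enolate oxygen of 9 then adds to an ortho C–F carbon and fluoride leaves from a Meisenheimer adduct stabilised by the ortho acyl group and the other two fluorines (intramolecular SNAr, forming O-1–C-8a). The closest known reaction type is the preparation of chromones and flavones from ketone enolates and 2-fluorobenzoyl chlorides, the oxygen counterpart of quinolone cycloaracylation. Ring C closes as a six-membered ring by O-attack on an aromatic sp2 carbon (6-exo-trig with respect to the C-8a–C-8 π bond), whereas attack by the central carbon of the dione would need a four-membered ring. No stereocentre is formed. The step needs C- over O-acylation, which complete pre-enolisation, the lithium counter-ion and low temperature should secure, the second equivalent of base taking the acidic dione proton so that unreacted 8 is not quenched; it also needs a single ring-closure product, which the substrate secures because the two ortho fluorines are equivalent and the para fluorine is out of reach.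

**Step 7**
Reactants: 10 4'-(benzyloxy)-5,7-difluoro-2',3',5'-trimethoxyflavone; 11 benzyl alcohol (first equivalent, which displaces the first fluoride)
Product: 13 4',5,7-tris(benzyloxy)-2',3',5'-trimethoxyflavone, via monofluoro flavone 12 (not isolated)
Conditions: BnOH (2.6 equiv), NaH (2.5 equiv), THF, 0 °C; then 10, THF/DMF, rt to 60 °C
Reagents that add atoms: benzyl alcohol (second equivalent of 11, which displaces the second fluoride; both equivalents react as sodium benzyl oxide made with NaH), OCc1ccccc1
Why: Twofold intermolecular SNAr in which two equivalents of sodium benzyl oxide each replace one fluoride (10 + 2 BnONa → 13 + 2 NaF); the C-7 (para) and C-5 (ortho) fluorides are both activated by the C-4 carbonyl, the first benzyloxy group sits meta to the remaining C–F carbon and should slow the second displacement only moderately, either order of displacement converges on 13, addition of alkoxide at C-2 is expected to be reversible, and ring B carries no leaving group.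

**Step 8**
Reactants: 13 4',5,7-tris(benzyloxy)-2',3',5'-trimethoxyflavone
Product: 14 5,7,4'-trihydroxy-2',3',5'-trimethoxyflavone
Conditions: H2 (1 atm), 10% Pd/C, THF/MeOH, rt
Reagents that add atoms: none
Why: Catalytic hydrogenolysis of three benzyl aryl ethers; the methyl ethers are inert and the C-2–C-3 double bond of the chromone (a vinylogous ester) should be reduced far more slowly than the O-benzyl bonds are cleaved, so the reaction is stopped after uptake of three equivalents of hydrogen.

**Compound list**
1 | syringaldehyde (4-hydroxy-3,5-dimethoxybenzaldehyde) | COc1cc(C=O)cc(OC)c1O | starting material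
2 | 4-(benzyloxy)-3,5-dimethoxybenzaldehyde | COc1cc(C=O)cc(OC)c1OCc1ccccc1 | intermediate
3 | 4-(benzyloxy)-2-bromo-3,5-dimethoxybenzaldehyde | COc1cc(C=O)c(Br)c(OC)c1OCc1ccccc1 | intermediate
4 | 4-(benzyloxy)-2,3,5-trimethoxybenzaldehyde | COc1cc(C=O)c(OC)c(OC)c1OCc1ccccc1 | intermediate
5 | rac-1-[4-(benzyloxy)-2,3,5-trimethoxyphenyl]ethanol (racemate) | COc1cc(C(C)O)c(OC)c(OC)c1OCc1ccccc1 | intermediate
6 | 1-[4-(benzyloxy)-2,3,5-trimethoxyphenyl]ethanone | COc1cc(C(C)=O)c(OC)c(OC)c1OCc1ccccc1 | intermediate
7 | 2,4,6-trifluorobenzoyl chloride | O=C(Cl)c1c(F)cc(F)cc1F | starting material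
8 | lithium 1-[4-(benzyloxy)-2,3,5-trimethoxyphenyl]ethenolate (lithium enolate of 6) | [Li+].C=C([O-])c1cc(OC)c(OCc2ccccc2)c(OC)c1OC | intermediate
9 | 1-[4-(benzyloxy)-2,3,5-trimethoxyphenyl]-3-(2,4,6-trifluorophenyl)propane-1,3-dione | COc1cc(C(=O)CC(=O)c2c(F)cc(F)cc2F)c(OC)c(OC)c1OCc1ccccc1 | intermediate
10 | 4'-(benzyloxy)-5,7-difluoro-2',3',5'-trimethoxyflavone (2-[4-(benzyloxy)-2,3,5-trimethoxyphenyl]-5,7-difluoro-4H-chromen-4-one) | COc1cc(-c2cc(=O)c3c(F)cc(F)cc3o2)c(OC)c(OC)c1OCc1ccccc1 | intermediate
11 | benzyl alcohol | OCc1ccccc1 | starting material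
12 | 4',7-bis(benzyloxy)-5-fluoro-2',3',5'-trimethoxyflavone (7-(benzyloxy)-2-[4-(benzyloxy)-2,3,5-trimethoxyphenyl]-5-fluoro-4H-chromen-4-one) | COc1cc(-c2cc(=O)c3c(F)cc(OCc4ccccc4)cc3o2)c(OC)c(OC)c1OCc1ccccc1 | intermediate
13 | 4',5,7-tris(benzyloxy)-2',3',5'-trimethoxyflavone (5,7-bis(benzyloxy)-2-[4-(benzyloxy)-2,3,5-trimethoxyphenyl]-4H-chromen-4-one) | COc1cc(-c2cc(=O)c3c(OCc4ccccc4)cc(OCc4ccccc4)cc3o2)c(OC)c(OC)c1OCc1ccccc1 | intermediate
14 | 5,7,4'-trihydroxy-2',3',5'-trimethoxyflavone (5,7-dihydroxy-2-(4-hydroxy-2,3,5-trimethoxyphenyl)-4H-chromen-4-one) | COc1cc(-c2cc(=O)c3c(O)cc(O)cc3o2)c(OC)c(OC)c1O | target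

**Step count**
Total steps: 8. Longest linear sequence: 8 steps, from syringaldehyde 1 to target 14.

**Steps most likely to fail**

1. Step 6. The enolate may be acylated at oxygen to give an enol ester, or twice at carbon, or the amide base may consume the acid chloride, so that too little dione reaches the ring closure. The fallback sets out from 6 and 7 and comes back at dione 9. Acid chloride 7 would be treated with 1H-benzotriazole and Et3N in CH2Cl2 to give the N-acylbenzotriazole (1H-benzotriazol-1-yl)(2,4,6-trifluorophenyl)methanone F1. Ketone 6 and F1 with MgBr2·OEt2 and i-Pr2NEt in CH2Cl2 at room temperature (soft enolisation, in which the magnesium chelate of the product directs acylation to carbon) should then give dione 9. This is isolated and closed with K2CO3 in DMF as in step 6.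

2. Step 7. The second fluoride displacement may stall once ring A carries a donor, or benzyl oxide may add at C-2 and open ring C faster than it substitutes. The fallback sets out from aldehyde 4 and comes back at 13; it gives up the fluoride tactic and takes the ring-A oxygens from a phloroglucinol ketone. Bought 2',4',6'-trihydroxyacetophenone would be benzylated at two of its three hydroxyls, leaving the one chelated to the carbonyl (BnBr, K2CO3, DMF), to give 1-[2,4-bis(benzyloxy)-6-hydroxyphenyl]ethanone F2. Claisen–Schmidt condensation of F2 with 4 (KOH, EtOH, rt) should give the 2'-hydroxychalcone (E)-1-[2,4-bis(benzyloxy)-6-hydroxyphenyl]-3-[4-(benzyloxy)-2,3,5-trimethoxyphenyl]prop-2-en-1-one F3. Oxidative cyclisation with catalytic I2 in DMSO at 120 °C should then give 13.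

3. Step 3. Hydrodebromination by methoxide-derived hydride, or attack of methoxide on the free aldehyde at 100 °C, may outrun C–O coupling at the doubly ortho-substituted bromide. The fallback sets out from bromide 3 and comes back at aldehyde 4; it makes the C–O bond through an organolithium instead of copper.
   - Acetalisation (ethylene glycol, TsOH, toluene, Dean–Stark) would give 2-[4-(benzyloxy)-2-bromo-3,5-dimethoxyphenyl]-1,3-dioxolane F4.
   - Bromine–lithium exchange (n-BuLi, THF, −78 °C) would give the aryllithium [3-(benzyloxy)-6-(1,3-dioxolan-2-yl)-2,4-dimethoxyphenyl]lithium F5.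
   - Trapping with B(OMe)3 would give dimethyl [3-(benzyloxy)-6-(1,3-dioxolan-2-yl)-2,4-dimethoxyphenyl]boronate F6.
   - Oxidation in the same flask (H2O2, NaOH, 0 °C) would give 3-(benzyloxy)-6-(1,3-dioxolan-2-yl)-2,4-dimethoxyphenol F7.
   - Methylation (MeI, K2CO3, DMF) would give 2-[4-(benzyloxy)-2,3,5-trimethoxyphenyl]-1,3-dioxolane F8.
   - Hydrolysis (1 M HCl, THF, rt) would release 4.

**Further compounds**
F1 | step 6 | (1H-benzotriazol-1-yl)(2,4,6-trifluorophenyl)methanone | O=C(c1c(F)cc(F)cc1F)n1nnc2ccccc21
F2 | step 7 | 1-[2,4-bis(benzyloxy)-6-hydroxyphenyl]ethanone | CC(=O)c1c(O)cc(OCc2ccccc2)cc1OCc1ccccc1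
F3 | step 7 | (E)-1-[2,4-bis(benzyloxy)-6-hydroxyphenyl]-3-[4-(benzyloxy)-2,3,5-trimethoxyphenyl]prop-2-en-1-one | COc1cc(/C=C/C(=O)c2c(O)cc(OCc3ccccc3)cc2OCc2ccccc2)c(OC)c(OC)c1OCc1ccccc1
F4 | step 3 | 2-[4-(benzyloxy)-2-bromo-3,5-dimethoxyphenyl]-1,3-dioxolane | COc1cc(C2OCCO2)c(Br)c(OC)c1OCc1ccccc1
F5 | step 3 | [3-(benzyloxy)-6-(1,3-dioxolan-2-yl)-2,4-dimethoxyphenyl]lithium | COc1cc(C2OCCO2)c([Li])c(OC)c1OCc1ccccc1
F6 | step 3 | dimethyl [3-(benzyloxy)-6-(1,3-dioxolan-2-yl)-2,4-dimethoxyphenyl]boronate | COB(OC)c1c(C2OCCO2)cc(OC)c(OCc2ccccc2)c1OC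
F7 | step 3 | 3-(benzyloxy)-6-(1,3-dioxolan-2-yl)-2,4-dimethoxyphenol | COc1cc(C2OCCO2)c(O)c(OC)c1OCc1ccccc1
F8 | step 3 | 2-[4-(benzyloxy)-2,3,5-trimethoxyphenyl]-1,3-dioxolane | COc1cc(C2OCCO2)c(OC)c(OC)c1OCc1ccccc1
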